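**Plan**

- Retrosynthesis: the (E)-styryl bridge is cut at its aryl–CH bond (Heck coupling with an 8-iodocoumarin). The coumarin on the ring CH is cut back to a 2,6-dimethoxyphenyl group (demethylation, ortho-formylation, Wittig–lactonisation). The cyclohexene is cut at its C=C bond (ring-closing metathesis). The open-chain diene is traced to a chiral butenolide by cutting the aryl–C, methyl–C and chain–C bonds.
- Enabling feature: in the cyclohexene (ring C: C1 quaternary with CH3 and the styryl group, C2 the aryl-bearing CH, C3=C4 with CH3 on C4, C5 and C6 methylenes) the only C=C lies between C3 and C4. Opening it leaves a vinyl group on C2 and a 3-methylbut-3-enyl arm on C1, an acyclic 1,7-diene that already holds both stereocentres.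
- Forward order: aryl cuprate addition and two enolate alkylations on a γ-lactone, zinc fragmentation to the open-chain diene, metathesis to ring C, CH2OH to vinyl on C1, annulation of the pyranone ring (coumarin B), and a final Heck coupling that attaches coumarin A.
- Stereochemistry: C5 of (S)-5-(hydroxymethyl)furan-2(5H)-one sends the aryl group to the opposite face (ring C2). The aryl group then sends the butenyl chain to its opposite face (ring C1). The auxiliary centre is erased when zinc unveils the vinyl group, and the (E)-alkene follows from the Heck mechanism.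

Key step: step 10

Remark: the target is read as (1R,2R) on ring C with the C2 coumarinyl and C1 styryl groups cis, and (S)-5-(hydroxymethyl)furan-2(5H)-one is taken as a purchasable chiral-pool lactone.

**Route**

Step 1
Reactants: 1 (S)-5-(hydroxymethyl)furan-2(5H)-one
Product: 2 (S)-5-{[(tert-butyldiphenylsilyl)oxy]methyl}furan-2(5H)-one
Conditions: TBDPSCl, imidazole, CH2Cl2, 0 °C → rt
Reagents that add atoms: tert-butyl(chloro)diphenylsilane, CC(C)(C)[Si](Cl)(c1ccccc1)c1ccccc1
Why: Imidazole-promoted silyl ether formation masks the primary alcohol against the organometallic and enolate steps and provides the bulky C5 group that steers step 2.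

Step 2
Reactants: 3 1,3-dimethoxybenzene; 2 (S)-5-{[(tert-butyldiphenylsilyl)oxy]methyl}furan-2(5H)-one
Product: 7 (4R,5S)-5-{[(tert-butyldiphenylsilyl)oxy]methyl}-4-(2,6-dimethoxyphenyl)dihydrofuran-2(3H)-one, via 2,6-dimethoxyphenyllithium 4 (not isolated), via lithium bis(2,6-dimethoxyphenyl)cuprate 5 (not isolated), via trimethylsilyl ketene acetal 6 (not isolated)
Conditions: 3 (2.2 equiv), n-BuLi, THF, 0 °C → rt; CuI (1.1 equiv), −40 °C; Me3SiCl then 2, −78 → −30 °C; aq. NH4Cl
Reagents that add atoms: none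
Why: Directed ortho-lithiation between the two methoxy groups and transmetalation give a Gilman diarylcuprate whose Me3SiCl-assisted conjugate addition to the butenolide should occur on the face opposite the C5 silyloxymethyl group, so that the new C4 stereocentre is set 4,5-trans by substrate control before the ketene acetal is hydrolysed on work-up.

Step 3
Reactants: 7 (4R,5S)-5-{[(tert-butyldiphenylsilyl)oxy]methyl}-4-(2,6-dimethoxyphenyl)dihydrofuran-2(3H)-one
Product: 9 (3S,4R,5S)-5-{[(tert-butyldiphenylsilyl)oxy]methyl}-4-(2,6-dimethoxyphenyl)-3-methyldihydrofuran-2(3H)-one, via lithium enolate 8 (not isolated)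
Conditions: LiN(SiMe3)2, THF, −78 °C; MeI, −78 → −40 °C
Reagents that add atoms: iodomethane, CI
Why: Lactone enolate alkylation in which iodomethane is expected to enter anti to the C4 aryl group, the C3 configuration being of no consequence because this centre is enolised again in step 5.

Step 4
Reactants: 10 3-methylbut-3-en-1-ol
Product: 11 4-iodo-2-methylbut-1-ene
Conditions: I2, PPh3, imidazole, CH2Cl2, 0 °C → rt
Reagents that add atoms: iodine, I-I
Why: Appel-type iodination (Garegg–Samuelsson conditions) converts the primary alcohol into the iodide by SN2 displacement of the alkoxyphosphonium ion and leaves the 1,1-disubstituted alkene alone.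

Step 5
Reactants: 9 (3S,4R,5S)-5-{[(tert-butyldiphenylsilyl)oxy]methyl}-4-(2,6-dimethoxyphenyl)-3-methyldihydrofuran-2(3H)-one; 11 4-iodo-2-methylbut-1-ene
Product: 13 (3S,4S,5S)-5-{[(tert-butyldiphenylsilyl)oxy]methyl}-4-(2,6-dimethoxyphenyl)-3-methyl-3-(3-methylbut-3-en-1-yl)dihydrofuran-2(3H)-one, via lithium enolate 12 (not isolated)
Conditions: LiN(iPr)2, THF, −78 → −40 °C; DMPU, 11, −78 → −10 °C
Reagents that add atoms: none
Why: Alkylation of the tetrasubstituted lactone enolate, in which the iodide should approach C3 on the face opposite the neighbouring C4 aryl group (1,2-induction in the five-membered ring), so that the quaternary centre forms with the butenyl chain trans and the methyl group cis to the aryl ring.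

Step 6
Reactants: 13 (3S,4S,5S)-5-{[(tert-butyldiphenylsilyl)oxy]methyl}-4-(2,6-dimethoxyphenyl)-3-methyl-3-(3-methylbut-3-en-1-yl)dihydrofuran-2(3H)-one
Product: 14 (3S,4S,5S)-4-(2,6-dimethoxyphenyl)-5-(hydroxymethyl)-3-methyl-3-(3-methylbut-3-en-1-yl)dihydrofuran-2(3H)-one
Conditions: Bu4NF, AcOH, THF, 0 °C → rt
Reagents that add atoms: none
Why: Fluoride-induced cleavage of the silyl ether, buffered with acetic acid so that the freed alkoxide does not translactonise.

Step 7
Reactants: 14 (3S,4S,5S)-4-(2,6-dimethoxyphenyl)-5-(hydroxymethyl)-3-methyl-3-(3-methylbut-3-en-1-yl)dihydrofuran-2(3H)-one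
Product: 15 (3S,4S,5S)-4-(2,6-dimethoxyphenyl)-5-(iodomethyl)-3-methyl-3-(3-methylbut-3-en-1-yl)dihydrofuran-2(3H)-one
Conditions: PPh3, I2, imidazole (premixed), CH2Cl2, 0 °C → rt
Reagents that add atoms: iodine, I-I
Why: Appel-type iodination of the unhindered primary alcohol places a halide β to the lactone oxygen, the arrangement needed for the reductive fragmentation in step 8.

Step 8
Reactants: 15 (3S,4S,5S)-4-(2,6-dimethoxyphenyl)-5-(iodomethyl)-3-methyl-3-(3-methylbut-3-en-1-yl)dihydrofuran-2(3H)-one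
Product: 16 (2S,3S)-3-(2,6-dimethoxyphenyl)-2-methyl-2-(3-methylbut-3-en-1-yl)pent-4-enoic acid
Conditions: Zn dust (activated), AcOH, THF, rt → 40 °C
Reagents that add atoms: none
Why: Zinc inserts into the C–I bond and the β-acyloxy organozinc expels the carboxylate (reductive β-elimination, the way iodolactones are returned to unsaturated acids), which opens the ring, unveils the vinyl group on the benzylic carbon and removes the auxiliary C5 centre while the two remaining stereocentres are untouched.

Step 9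
Reactants: 16 (2S,3S)-3-(2,6-dimethoxyphenyl)-2-methyl-2-(3-methylbut-3-en-1-yl)pent-4-enoic acid
Product: 17 (2S)-2-[(1R)-1-(2,6-dimethoxyphenyl)prop-2-en-1-yl]-2,5-dimethylhex-5-en-1-ol
Conditions: LiAlH4, THF, 0 °C → reflux; aq. NaOH work-up
Reagents that add atoms: none
Why: Hydride reduction of the carboxylic acid with LiAlH4 gives the neopentyl primary alcohol and leaves isolated alkenes and aryl ethers alone.

Step 10
Reactants: 17 (2S)-2-[(1R)-1-(2,6-dimethoxyphenyl)prop-2-en-1-yl]-2,5-dimethylhex-5-en-1-ol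
Product: 18 [(1S,2R)-2-(2,6-dimethoxyphenyl)-1,4-dimethylcyclohex-3-en-1-yl]methanol
Conditions: second-generation Grubbs catalyst (H2IMes)(PCy3)Cl2Ru=CHPh (5 mol %), CH2Cl2 (0.01 M), 40 °C
Reagents that add atoms: none
Why: The ruthenium benzylidene exchanges onto the monosubstituted vinyl group of 17, the new alkylidene adds across the 1,1-disubstituted alkene of the same molecule in a [2+2] step, and cycloreversion of the ruthenacyclobutane releases the cyclohexene while ethylene escapes. The closest known reaction type is ring-closing metathesis of a 1,7-diene with one monosubstituted and one 1,1-disubstituted alkene to a 1-methylcyclohexene. Ring C closes as a six-membered carbocycle by forming the C3=C4 double bond between the former vinyl CH and the former isopropenyl carbon. No stereocentre is created, and the quaternary C1 and benzylic C2 are sp3 carbons remote from the metal that keep the configuration set in steps 2 and 5. The step needs cyclisation to win over intermolecular metathesis and a single alkene position: high dilution and the Thorpe–Ingold effect of the quaternary carbon favour closure, only two alkenes are present, and keeping the fourth substituent on C1 as CH2OH (not yet vinyl) rules out a competing cyclopentene closure.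

Step 11
Reactants: 18 [(1S,2R)-2-(2,6-dimethoxyphenyl)-1,4-dimethylcyclohex-3-en-1-yl]methanol
Product: 19 (1S,2S)-2-(2,6-dimethoxyphenyl)-1,4-dimethylcyclohex-3-ene-1-carbaldehyde
Conditions: Dess–Martin periodinane, CH2Cl2, 0 °C → rt
Reagents that add atoms: none
Why: Dess–Martin oxidation of the primary alcohol stops at the aldehyde, which has no α-hydrogen and therefore cannot epimerise.

Step 12
Reactants: 19 (1S,2S)-2-(2,6-dimethoxyphenyl)-1,4-dimethylcyclohex-3-ene-1-carbaldehyde
Product: 20 2-[(1R,6R)-6-ethenyl-3,6-dimethylcyclohex-2-en-1-yl]-1,3-dimethoxybenzene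
Conditions: Ph3PCH3Br, KOtBu, THF, 0 °C → rt
Reagents that add atoms: methyltriphenylphosphonium bromide, C[P+](c1ccccc1)(c1ccccc1)c1ccccc1.[Br-]
Why: Wittig methylenation of the hindered but non-enolisable aldehyde gives the vinyl group on the quaternary carbon.

Step 13
Reactants: 20 2-[(1R,6R)-6-ethenyl-3,6-dimethylcyclohex-2-en-1-yl]-1,3-dimethoxybenzene
Product: 21 2-[(1R,6R)-6-ethenyl-3,6-dimethylcyclohex-2-en-1-yl]-3-methoxyphenol
Conditions: NaSEt, DMF, 130 °C; dilute HCl work-up at 0 °C
Reagents that add atoms: none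
Why: Thiolate demethylation (SN2 attack of ethanethiolate on an O-methyl group) should stop after one ether because the phenoxide formed deactivates the ring, and the two methoxy groups are equivalent so that only one phenol can result.

Step 14
Reactants: 21 2-[(1R,6R)-6-ethenyl-3,6-dimethylcyclohex-2-en-1-yl]-3-methoxyphenol
Product: 23 3-[(1R,6R)-6-ethenyl-3,6-dimethylcyclohex-2-en-1-yl]-2-hydroxy-4-methoxybenzaldehyde, via salicyl alcohol 22 (not isolated)
Conditions: MgCl2, Et3N, (CH2O)n, MeCN, reflux
Reagents that add atoms: paraformaldehyde (as formaldehyde), C=O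
Why: Magnesium-mediated ortho-formylation (Casnati–Skattebøl reaction) delivers formaldehyde within the magnesium phenoxide chelate to the only free ortho position, and a second formaldehyde oxidises the benzylic alkoxide to the aldehyde under basic conditions that spare the alkenes.

Step 15
Reactants: 23 3-[(1R,6R)-6-ethenyl-3,6-dimethylcyclohex-2-en-1-yl]-2-hydroxy-4-methoxybenzaldehyde
Product: 25 8-[(1R,6R)-6-ethenyl-3,6-dimethylcyclohex-2-en-1-yl]-7-methoxy-2H-chromen-2-one, via ethyl (Z)-2-hydroxycinnamate 24 (not isolated)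
Conditions: Ph3P=CHCO2Et, PhNEt2, reflux
Reagents that add atoms: ethyl (triphenylphosphoranylidene)acetate, CCOC(=O)C=P(c1ccccc1)(c1ccccc1)c1ccccc1
Why: Wittig olefination of the salicylaldehyde with the stabilised ylide, followed by thermal E/Z equilibration and lactonisation of the (Z)-cinnamate (the standard coumarin synthesis from salicylaldehydes), closes the pyranone ring of coumarin B.

Step 16
Reactants: 26 umbelliferone (7-hydroxy-2H-chromen-2-one)
Product: 27 7-hydroxy-8-iodo-2H-chromen-2-one
Conditions: I2, KI, 20% aq. NH3, rt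
Reagents that add atoms: iodine, I-I
Why: Electrophilic aromatic iodination of the phenoxide, which under these conditions is known to take place at C8, the ortho position flanked by the two oxygen-bearing carbons.

Step 17
Reactants: 27 7-hydroxy-8-iodo-2H-chromen-2-one
Product: 28 8-iodo-7-methoxy-2H-chromen-2-one
Conditions: MeI, K2CO3, acetone, reflux
Reagents that add atoms: iodomethane, CI
Why: Williamson O-methylation of the phenol under mild carbonate conditions that leave the lactone intact.

Step 18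
Reactants: 25 8-[(1R,6R)-6-ethenyl-3,6-dimethylcyclohex-2-en-1-yl]-7-methoxy-2H-chromen-2-one; 28 8-iodo-7-methoxy-2H-chromen-2-one
Product: 29 7-methoxy-8-[(E)-2-[(1R,2R)-2-(7-methoxy-2-oxo-2H-chromen-8-yl)-1,4-dimethylcyclohex-3-en-1-yl]ethenyl]-2H-chromen-2-one
Conditions: Pd(OAc)2 (10 mol %), P(o-tol)3 (20 mol %), Et3N, DMF, 90 °C
Reagents that add atoms: none
Why: Heck reaction in which the arylpalladium iodide adds to the terminal carbon of the vinyl group and syn-β-hydride elimination can only take the benzylic hydrogen because the other neighbour is quaternary, which should give the (E)-styrene without double-bond migration, as in Heck couplings of iodocoumarins with 2-methylbut-3-en-2-ol.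

**Compound list**

1 | (S)-5-(hydroxymethyl)furan-2(5H)-one | O=C1C=C[C@@H](CO)O1 | starting material
2 | (S)-5-{[(tert-butyldiphenylsilyl)oxy]methyl}furan-2(5H)-one | O=C1C=C[C@@H](CO[Si](c2ccccc2)(c2ccccc2)C(C)(C)C)O1 | intermediate
3 | 1,3-dimethoxybenzene | COc1cccc(OC)c1 | starting material
4 | 2,6-dimethoxyphenyllithium | [Li]c1c(OC)cccc1OC | intermediate
5 | lithium bis(2,6-dimethoxyphenyl)cuprate, Li[Cu(C6H3(OMe)2)2] | [Li+].COc1cccc(OC)c1[Cu-]c1c(OC)cccc1OC | intermediate
6 | tert-butyl{[(2S,3R)-3-(2,6-dimethoxyphenyl)-5-[(trimethylsilyl)oxy]-2,3-dihydrofuran-2-yl]methoxy}diphenylsilane (trimethylsilyl ketene acetal of 7) | C[Si](C)(C)OC1=C[C@H](c2c(OC)cccc2OC)[C@@H](CO[Si](c2ccccc2)(c2ccccc2)C(C)(C)C)O1 | intermediate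
7 | (4R,5S)-5-{[(tert-butyldiphenylsilyl)oxy]methyl}-4-(2,6-dimethoxyphenyl)dihydrofuran-2(3H)-one (4,5-trans) | O=C1C[C@H](c2c(OC)cccc2OC)[C@@H](CO[Si](c2ccccc2)(c2ccccc2)C(C)(C)C)O1 | intermediate
8 | lithium (4R,5S)-5-{[(tert-butyldiphenylsilyl)oxy]methyl}-4-(2,6-dimethoxyphenyl)-4,5-dihydrofuran-2-olate (lithium enolate of 7) | [Li]OC1=C[C@H](c2c(OC)cccc2OC)[C@@H](CO[Si](c2ccccc2)(c2ccccc2)C(C)(C)C)O1 | intermediate
9 | (3S,4R,5S)-5-{[(tert-butyldiphenylsilyl)oxy]methyl}-4-(2,6-dimethoxyphenyl)-3-methyldihydrofuran-2(3H)-one | O=C1[C@@H](C)[C@H](c2c(OC)cccc2OC)[C@@H](CO[Si](c2ccccc2)(c2ccccc2)C(C)(C)C)O1 | intermediate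
10 | 3-methylbut-3-en-1-ol | CC(=C)CCO | starting material
11 | 4-iodo-2-methylbut-1-ene | CC(=C)CCI | intermediate
12 | lithium (4S,5S)-5-{[(tert-butyldiphenylsilyl)oxy]methyl}-4-(2,6-dimethoxyphenyl)-3-methyl-4,5-dihydrofuran-2-olate (lithium enolate of 9) | [Li]OC1=C(C)[C@H](c2c(OC)cccc2OC)[C@@H](CO[Si](c2ccccc2)(c2ccccc2)C(C)(C)C)O1 | intermediate
13 | (3S,4S,5S)-5-{[(tert-butyldiphenylsilyl)oxy]methyl}-4-(2,6-dimethoxyphenyl)-3-methyl-3-(3-methylbut-3-en-1-yl)dihydrofuran-2(3H)-one (3-methyl cis to aryl) | O=C1[C@@](C)(CCC(C)=C)[C@H](c2c(OC)cccc2OC)[C@@H](CO[Si](c2ccccc2)(c2ccccc2)C(C)(C)C)O1 | intermediate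
14 | (3S,4S,5S)-4-(2,6-dimethoxyphenyl)-5-(hydroxymethyl)-3-methyl-3-(3-methylbut-3-en-1-yl)dihydrofuran-2(3H)-one | O=C1[C@@](C)(CCC(C)=C)[C@H](c2c(OC)cccc2OC)[C@@H](CO)O1 | intermediate
15 | (3S,4S,5S)-4-(2,6-dimethoxyphenyl)-5-(iodomethyl)-3-methyl-3-(3-methylbut-3-en-1-yl)dihydrofuran-2(3H)-one | O=C1[C@@](C)(CCC(C)=C)[C@H](c2c(OC)cccc2OC)[C@@H](CI)O1 | intermediate
16 | (2S,3S)-3-(2,6-dimethoxyphenyl)-2-methyl-2-(3-methylbut-3-en-1-yl)pent-4-enoic acid | OC(=O)[C@@]([C@@H](C=C)c1c(OC)cccc1OC)(C)CCC(C)=C | intermediate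
17 | (2S)-2-[(1R)-1-(2,6-dimethoxyphenyl)prop-2-en-1-yl]-2,5-dimethylhex-5-en-1-ol | OC[C@@]([C@@H](C=C)c1c(OC)cccc1OC)(C)CCC(C)=C | intermediate
18 | [(1S,2R)-2-(2,6-dimethoxyphenyl)-1,4-dimethylcyclohex-3-en-1-yl]methanol (aryl and CH2OH cis) | OC[C@@]1(C)CCC(C)=C[C@H]1c1c(OC)cccc1OC | intermediate
19 | (1S,2S)-2-(2,6-dimethoxyphenyl)-1,4-dimethylcyclohex-3-ene-1-carbaldehyde | O=C[C@@]1(C)CCC(C)=C[C@H]1c1c(OC)cccc1OC | intermediate
20 | 2-[(1R,6R)-6-ethenyl-3,6-dimethylcyclohex-2-en-1-yl]-1,3-dimethoxybenzene | C=C[C@@]1(C)CCC(C)=C[C@H]1c1c(OC)cccc1OC | intermediate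
21 | 2-[(1R,6R)-6-ethenyl-3,6-dimethylcyclohex-2-en-1-yl]-3-methoxyphenol | C=C[C@@]1(C)CCC(C)=C[C@H]1c1c(OC)cccc1O | intermediate
22 | 2-[(1R,6R)-6-ethenyl-3,6-dimethylcyclohex-2-en-1-yl]-6-(hydroxymethyl)-3-methoxyphenol | C=C[C@@]1(C)CCC(C)=C[C@H]1c1c(OC)ccc(CO)c1O | intermediate
23 | 3-[(1R,6R)-6-ethenyl-3,6-dimethylcyclohex-2-en-1-yl]-2-hydroxy-4-methoxybenzaldehyde | C=C[C@@]1(C)CCC(C)=C[C@H]1c1c(OC)ccc(C=O)c1O | intermediate
24 | ethyl (Z)-3-{3-[(1R,6R)-6-ethenyl-3,6-dimethylcyclohex-2-en-1-yl]-2-hydroxy-4-methoxyphenyl}prop-2-enoate | C=C[C@@]1(C)CCC(C)=C[C@H]1c1c(OC)ccc(/C=C\C(=O)OCC)c1O | intermediate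
25 | 8-[(1R,6R)-6-ethenyl-3,6-dimethylcyclohex-2-en-1-yl]-7-methoxy-2H-chromen-2-one | C=C[C@@]1(C)CCC(C)=C[C@H]1c1c(OC)ccc2ccc(=O)oc12 | intermediate
26 | umbelliferone (7-hydroxy-2H-chromen-2-one) | O=c1ccc2ccc(O)cc2o1 | starting material
27 | 7-hydroxy-8-iodo-2H-chromen-2-one | O=c1ccc2ccc(O)c(I)c2o1 | intermediate
28 | 8-iodo-7-methoxy-2H-chromen-2-one | COc1ccc2ccc(=O)oc2c1I | intermediate
29 | 7-methoxy-8-[(E)-2-[(1R,2R)-2-(7-methoxy-2-oxo-2H-chromen-8-yl)-1,4-dimethylcyclohex-3-en-1-yl]ethenyl]-2H-chromen-2-one | COc1ccc2ccc(=O)oc2c1/C=C/[C@@]1(C)CCC(C)=C[C@H]1c1c(OC)ccc2ccc(=O)oc12 | target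

**Step count and risks**

Total step count: 18. Longest linear sequence: 15 steps (steps 1–3, 5–15 and 18); steps 4, 16 and 17 make the two side fragments.

Steps most likely to fail:

- **Step 5.** The hindered, strongly basic tetrasubstituted enolate may dehydroiodinate the homoallylic iodide (E2 to isoprene) faster than it is alkylated at the congested carbon next to the aryl group. Raising the temperature to compensate could erode the facial selectivity. The fallback sets out from 9: enolate 12 is alkylated with commercial 2-(2-bromoethyl)-2-methyl-1,3-dioxolane (LiN(iPr)2, DMPU, THF), an electrophile that cannot eliminate to a conjugated diene. This should give (3S,4S,5S)-5-{[(tert-butyldiphenylsilyl)oxy]methyl}-4-(2,6-dimethoxyphenyl)-3-methyl-3-[2-(2-methyl-1,3-dioxolan-2-yl)ethyl]dihydrofuran-2(3H)-one F1. Mild ketal hydrolysis (PPTS, acetone/H2O, rt) then gives (3S,4S,5S)-5-{[(tert-butyldiphenylsilyl)oxy]methyl}-4-(2,6-dimethoxyphenyl)-3-methyl-3-(3-oxobutyl)dihydrofuran-2(3H)-one F2. Wittig methylenation of the ketone (Ph3PCH3Br, KOtBu, THF, 0 °C), to which the hindered lactone carbonyl should be inert, comes back to the route at 13.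

- **Step 2.** Transfer of the doubly ortho-substituted aryl group from copper may be sluggish, so that the butenolide is consumed by 1,2-addition or enolisation before conjugate addition occurs. The fallback sets out from 2 and uses a palladium-catalysed reductive Heck reaction (hydroarylation) with commercial 2-iodo-1,3-dimethoxybenzene (Pd(OAc)2, Et3N, HCO2H, DMF, 70 °C). The arylpalladium iodide adds syn across the butenolide C=C on the face away from the C5 substituent. The resulting alkylpalladium on C3 has no syn β-hydrogen and is reduced by formate. This arrives directly at 7 and makes no new compound (F0).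

- **Step 18.** Carbopalladation between the doubly ortho-substituted arylpalladium and the neopentyl-type alkene may be slow, so that deiodination of the aryl iodide, precipitation of palladium or arylation at a coumarin C3=C4 bond takes over. The fallback sets out from 25 and replaces the Heck bond formation by a Suzuki–Miyaura coupling. Cross-metathesis of 25 with vinylboronic acid pinacol ester (second-generation Hoveyda–Grubbs catalyst (H2IMes)Cl2Ru=CH(C6H4-2-OiPr), CH2Cl2, 40 °C) should give 8-{(1R,6R)-3,6-dimethyl-6-[(E)-2-(4,4,5,5-tetramethyl-1,3,2-dioxaborolan-2-yl)ethenyl]cyclohex-2-en-1-yl}-7-methoxy-2H-chromen-2-one F3. Coupling of F3 with 28 (Pd(OAc)2, SPhos, K3PO4, toluene/H2O, 80 °C) comes back to the route at the target 29.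

**Further compounds**

F1 | step 5 | (3S,4S,5S)-5-{[(tert-butyldiphenylsilyl)oxy]methyl}-4-(2,6-dimethoxyphenyl)-3-methyl-3-[2-(2-methyl-1,3-dioxolan-2-yl)ethyl]dihydrofuran-2(3H)-one | O=C1[C@@](C)(CCC2(C)OCCO2)[C@H](c2c(OC)cccc2OC)[C@@H](CO[Si](c2ccccc2)(c2ccccc2)C(C)(C)C)O1
F2 | step 5 | (3S,4S,5S)-5-{[(tert-butyldiphenylsilyl)oxy]methyl}-4-(2,6-dimethoxyphenyl)-3-methyl-3-(3-oxobutyl)dihydrofuran-2(3H)-one | O=C1[C@@](C)(CCC(C)=O)[C@H](c2c(OC)cccc2OC)[C@@H](CO[Si](c2ccccc2)(c2ccccc2)C(C)(C)C)O1
F0 | step 2 | none | none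
F3 | step 18 | 8-{(1R,6R)-3,6-dimethyl-6-[(E)-2-(4,4,5,5-tetramethyl-1,3,2-dioxaborolan-2-yl)ethenyl]cyclohex-2-en-1-yl}-7-methoxy-2H-chromen-2-one | CC1(C)OB(OC1(C)C)/C=C/[C@@]2(C)CCC(C)=C[C@H]2c2c(OC)ccc3ccc(=O)oc23
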